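All runs were generated by integration from invented constants; scatter was added.

In a one-step world every substrate lost would stand as target, yet by 30.0 h the grey and ochre runs have lost 62.9% of the charge and hold 31.1% as target. At that reading their targets differ by 0.6 percentage points, with a scatter of 1 point, and the impurity charge of the flask, 0.0670 M, lies between theirs, so I pool the two runs into one curve.

| flask | substrate | gas phase | protic impurity | catalyst | remark | time |
|---|---|---|---|---|---|---|
| grey | 0.67 M | 40 mM (held) | 0.045 M | 3.4 mM | run made earlier |  |
| ochre | 0.67 M | 40 mM (held) | 0.10 M | 3.4 mM | run made earlier |  |
| flask | 0.67 M | 40 mM (held) | 0.0670 M | 3.4 mM |  | 25 h |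

- grey (time / h: target / %, substrate / %): 2.50: 4.8, 95.5; 4.00: 9.1, 92.9; 6.00: 12.8, 86.5; 10.0: 16.2, 76.3; 20.0: 26.8, 56.2; 30.0: 31.4, 36.3
- ochre (time / h: target / %, substrate / %): 2.50: 3.1, 95.5; 4.00: 8.4, 92.9; 6.00: 10.5, 86.1; 10.0: 17.9, 76.7; 20.0: 25.9, 56.0; 30.0: 30.8, 38.0

(standard deviation of a reading: 1 percentage point)

- at the start none of the gas is dissolved
- steps thought possible: gas phase <-> dissolved gas; substrate + dissolved gas + catalyst -> catalyst + target; dissolved gas + protic impurity -> quenched reagent; target <-> isomer of the product

1. the target standing at 25 h, as a percentage of the substrate charged
2. the change that raises the amount of target at 25 h, in percent of the substrate charged most ("none" if none brings more than 2 percentage points) (north-west / north / north-east / none)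
3. amount of target at 25 h, in percent of the substrate charged, after north

- north-west: doubling the saturation concentration of gas phase, all else as stated
- north: doubling the amount of catalyst, all else as stated
- north-east: doubling the transfer coefficient of the gas phase, all else as stated

The pooled target stands at 17.0% after 10.0 h and 26.4% after 20.0 h, so successive equal intervals gain 9.3 points and then 4.7 points. The rise ratio, the gain of one interval divided by the gain of the interval before, reads 0.511, and the first interval gives 0.547. A pseudo-first-order approach to a plateau has a constant ratio, and these two readings of it lie close together.

A curve bending downward lies above its chord, so the pooled readings, with their scatter, put the target at 25 h no lower than about 28.7%. It lies under the extended earlier chord, so the same readings put it no higher than about 31.0%. If the ratio holds steady, the first half of the last interval takes the share one over one plus the root of the ratio, and I commit to 29.1%.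

The forecast gives 29%, inside my bracket, with north-west as the best change and 30.5% after north, on the ground that “The reaction is therefore limited by gas transfer”. The flask gives 28.9%, above the lower edge and below my figure. North-west adds 15 points, north-east 8.3 points and north 5.4 points, so north-west is best and north reaches 34.3%.

    gas phase ⇌ dissolved gas, rate k1*(csat - [dissolved gas]) (kL = 0.570 h⁻¹)
    substrate + dissolved gas + catalyst → catalyst + target (k = 710 L² mol⁻² h⁻¹)
    dissolved gas + protic impurity → quenched reagent (k = 0.260 L mol⁻¹ h⁻¹)
    target ⇌ isomer of the product (K = 2.20, k = 0.0770 h⁻¹)

The flask's target gains 19.5% in its first 12.5 h and 9.4 points in the next equal stretch, a ratio of 0.482, where the rise ratio scaled to that stretch gives 0.432. The neighbouring flask is the same flask left until 40 h. The last chord, extended, puts its target no higher than about 35.8%, and one more interval at the ratio gives 33.5%. That flask holds 34.0% as target.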